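## Analysis of the target

Numbering used throughout: C1 (CH2), C2 (=CH), C3 (enol-ether carbon), C4 (C(CH3)OH), C5 (CH2), C6 (CHOAc), C7 and C8 (butenolide β- and γ-carbons), C9 (=CH), C10 (C(CH3)–O), C11 (butenolide α-carbon), C12 (lactone C=O), C13 (CH2OAc).

The target is a ten-membered carbocycle (C1–C10) bridged by an oxygen between C3 and C10, so that O, C3, C2, C1 and C10 form a 2,3-dihydrofuran with the enol-ether double bond C2=C3. It is fused through C7–C8 to a butenolide (O, C12, C11, C7, C8) that carries the acetoxymethyl carbon C13 on C11. The lactone is a γ-ylidene butenolide: C8=C9 is exocyclic to the lactone and endocyclic to the carbocycle, with C7 and C10 cis (the (E) descriptor, because the ring oxygen outranks C7). There are three stereocentres, all (S): the quaternary ether carbon C10, the tertiary carbinol C4 and the acetoxy-bearing C6. C4 and C6 are 1,3-anti, whereas C10 is related to them only across the ring. Sensitive groups are the enol ether with its allylic tertiary hydroxyl (acid), the cross-conjugated ylidene lactone (base, nucleophiles, reductants) and the two acetates; the C4 hydroxyl also lies within reach of C8. The difficulty is to close a strained, doubly annulated medium ring while relating C4 to the remote C10, and to carry a butenolide equivalent through the chemistry that does so. The route rests on the unit C4–C5–C6, an aldol pattern whose acceptor carbon C4 hangs on the enol-ether carbon C3 of an already closed dihydrofuran, and on a 2-silylfuran spanning C7, C8, C11 and C12 as a latent ylidene butenolide.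

## Retrosynthetic reasoning

**Butenolide from a silylfuran (30 ⇒ 29 ⇒ 26).** The C8=C9 double bond is removed by adding the elements of water across it to give lactol 29. Its C12 carbonyl and C8 hydroxyl are traced back to the 2-silylfuran 26 by sensitised photooxygenation (through 27 and 28). The cut is made here because a butenolide would not survive organolithium or reducing steps, whereas the furan does. The silicon on C12 decides which α-carbon becomes the carbonyl, and the ring allows only the cis arrangement of C7 and C10.

**Acetates and the C6 stereocentre (26 ⇒ 25 ⇒ 24 ⇒ 23).** The two acetates come from triol 25, with the tertiary C4 hydroxyl left free on steric grounds, and 25 from silyl ether 24. The C6 carbinol is cut back to the C6 ketone of 23. The forward reduction has to deliver hydride from the C4 hydroxyl so that C6 ends up 1,3-anti to C4, which is the relationship in the target.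

**Key disconnection C4–C5 (23 ⇒ 21).** The β-hydroxy ketone 23 is opened between C4 and C5. This is the only bond whose cleavage gives two carbonyl groups that are both easy to install, a C4 methyl ketone on the dihydrofuran and a C6 furyl ketone, and it leaves the rigid C3–O–C10 bridge intact to pre-organise the chain. The forward step is a Reformatsky-type closure: divalent samarium turns the C5 bromide of 21 into the enolate 22, which must find the C4 ketone on the face dictated by C10.

**Bromoacetyl group (21 ⇒ 20 ⇒ 19 ⇒ 17).** The bromide is exchanged for the chloride of 20, and the C4 ketone is taken back to the carbinol of 19. The C6–C7 bond is then cut to the C7 bromide of 17. The α-halo ketone is the least robust group of the precursor, so it is introduced last, by acylation of the C7 aryllithium. That step tolerates a C4 alkoxide but would not tolerate a C4 ketone, which is why C4 is carried at the alcohol level until then. No electrophilic halogen and no palladium are needed next to the enol ether.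

**Furan silyl group and protecting group (17 ⇒ 16 ⇒ 15).** The secondary silyl ether of 16 keeps the C4 oxygen inert until that point. The C12 silyl group is disconnected to the only remaining furan C–H of 15; it has to be put on by metalation before any ketone exists.

**Enol ether C3–O (15 ⇒ 14).** The dihydrofuran is opened at its C3–O bond to the homopropargylic tertiary alcohol 14. An internal alkyne that already carries C4 gives the substituted enol ether in one catalytic, redox-neutral step. It avoids deprotonating a dihydrofuran with alkyllithium in the presence of the C7 bromide.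

**Fragment union C8–C9 (14 ⇒ 5 + 12).** The bond between the furan carbon C8 and C9 is cut to bromofuran 5 and epoxide 12. The epoxide delivers C9 as a CH2 group directly, so no oxygen has to be removed later next to the bromide, and it releases the C10 tertiary alcohol without touching the stereocentre. The bromine of 5 directs the lithiation to C8 and later becomes the C7 handle.

**Fragments (12 ⇒ 7 + 9; 9 ⇒ 8; 7 ⇒ 6; 5 ⇒ 4 ⇒ 3 ⇒ 1).** Epoxide 12 comes from tosylate 9 and alkyne 7 by opening and re-closing, which transposes the epoxide while the purchased stereocentre of 8 becomes C10. Furan 5 comes from symmetric 1 by differentiating the two bromines, one into C13 and one kept.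

## Alternatives that were turned down

**Alternative 1:** Disconnection of C9–C10. An alkenyl iodide at C9, on a butenolide that is already complete, would be metalated with NiCl2/CrCl2 and added to a C10 methyl ketone (Nozaki–Hiyama–Kishi closure), giving the ten-membered tertiary allylic alcohol A1 with C3/C4 held as an acetonide.
- For it: the ylidene butenolide and its geometry are in place before ring closure, so no furan has to be oxidised beside an enol ether at the end. On this point it is stronger than the chosen route. C4 is also set early and independently as part of a protected diol.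
- Against it: alkenylchromium reagents add to ketones far more slowly than to aldehydes, and here the ketone closure would also have to form a medium ring from an open chain. The quaternary C10 centre would be created under remote control by C4 and C6. The iodoalkene is conjugated to a lactone that low-valent chromium can reduce. A1 would still need acetonide removal, selective oxidation at C3 and an acid-promoted cyclodehydration to the enol ether in the presence of the ylidene lactone.
- Comparison: the chosen route buys C10 and lets it control C4 through a short, rigid tether. It closes the ring onto a bridged substrate and needs no redox change on the carbocycle after closure other than one ketone reduction.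

**Alternative 2:** Disconnection of C10–O. In a preformed ten-membered ring, the enol oxygen of a C3 ketone would add across the ring to C10 of a C8–C9–C10 enone, giving the oxygen-bridged C8 ketone A2 with the dihydrofuran and C10 formed together.
- For it: one atom-economic step makes the bridge and the quaternary centre, and the butenolide then arises by lactonisation without any oxidant. Here too it is stronger at the late stage.
- Against it: the ten-membered carbocycle, which is the real problem, must be made first, with a trisubstituted enone and a tetrasubstituted alkylidene ester of defined geometry. The ambident enolate can attack through C2 instead of oxygen. Conjugate addition of oxygen to a β,β-disubstituted enone is reversible, and A2 is a β-alkoxy ketone that can revert during the later enol-lactonisation. The C10 configuration would depend on ring conformation.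
- Comparison: the chosen route forms the C10–O bond irreversibly with purchased configuration and spends its ring closure on a C–C bond that is trapped as a samarium aldolate.

**Alternative 3:** Disconnection of C1–C10 by an anionic oxy-Cope rearrangement. In the substrate the bond C3–C8 closes a six-membered ring; its C3 potassium alkoxide would undergo the [3,3] shift, giving the ten-membered C3 ketone A3 with the C8=C9 ylidene and C10.
- For it: ring expansion avoids the entropic cost of an end-to-end cyclisation and sets the C8=C9 geometry and C10 together. On ring formation as such it is at least as strong as the chosen aldol closure.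
- Against it: the six-membered precursor needs four stereocentres (C3, C4, C6 and the quaternary C8 at the lactone γ-position) before the key step. A potassium alkoxide would be generated next to a butenolide and a neighbouring silyl ether, which invites acyl and silyl transfer. C10 would derive from the geometry of a fully substituted silyl enol ether and a chair/boat preference. A3 still requires cleavage of a tertiary silyl ether, cyclodehydration to the enol ether and differentiation of three kinds of silyl ether.
- Comparison: the chosen route has one stereocentre before the key step and five steps after it, and its fragments are joined convergently.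

Key step: step 14

Remark: (R)-2-methylglycidol 8 and (S)-but-3-yn-2-ol 6 are taken as purchasable single enantiomers; the carbinol centre of 6 is a spectator that is erased in step 12, so its antipode or the racemate would serve equally.

## Route

Step 1
Reactants: 1 3,4-dibromofuran
Product: 3 4-bromofuran-3-carbaldehyde, via 4-bromofuran-3-yllithium 2 (not isolated)
Conditions: n-BuLi, Et2O, −78 °C; DMF, −78 °C; H2O
Reagents that add atoms: N,N-dimethylformamide, CN(C)C=O
Why: Mono bromine–lithium exchange of the symmetric dibromide at −78 °C (the 3-lithiofuran ring-opens on warming) followed by formylation; the second bromine is kept as the handle for steps 7 and 11.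

Step 2
Reactants: 3 4-bromofuran-3-carbaldehyde
Product: 4 (4-bromofuran-3-yl)methanol
Conditions: NaBH4, MeOH, 0 °C
Reagents that add atoms: none
Why: Chemoselective hydride reduction of the aldehyde; the aryl bromide is inert to NaBH4.

Step 3
Reactants: 4 (4-bromofuran-3-yl)methanol
Product: 5 [(4-bromofuran-3-yl)methoxy]tri(propan-2-yl)silane
Conditions: iPr3SiCl, imidazole, DMF, rt
Reagents that add atoms: chlorotri(propan-2-yl)silane, CC(C)[Si](Cl)(C(C)C)C(C)C
Why: Standard silylation; the bulky silyl ether survives the organolithium, Lewis-acid and short fluoride treatments ahead and is removed only in step 16.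

Step 4
Reactants: 6 (S)-but-3-yn-2-ol
Product: 7 (S)-(but-3-yn-2-yloxy)triethylsilane
Conditions: Et3SiCl, imidazole, CH2Cl2, 0 °C
Reagents that add atoms: chlorotriethylsilane, CC[Si](Cl)(CC)CC
Why: Silylation of the propargylic alcohol so that the alkyne can be metalated; the triethylsilyl group is chosen because fluoride removes it in step 10 without touching the primary triisopropylsilyl ether.

Step 5
Reactants: 8 (R)-2-methylglycidol
Product: 9 (S)-(2-methyloxiran-2-yl)methyl 4-methylbenzenesulfonate
Conditions: TsCl, Et3N, DMAP (cat.), CH2Cl2, 0 °C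
Reagents that add atoms: 4-methylbenzenesulfonyl chloride, Cc1ccc(cc1)S(Cl)(=O)=O
Why: Sulfonylation of the primary alcohol; no bond to the stereocentre is touched, and the descriptor changes from (R) to (S) only because the tosyloxymethyl group now outranks the ring CH2.

Step 6
Reactants: 7 (S)-(but-3-yn-2-yloxy)triethylsilane; 9 (S)-(2-methyloxiran-2-yl)methyl 4-methylbenzenesulfonate
Product: 12 triethyl{[(2S)-5-[(2S)-2-methyloxiran-2-yl]pent-3-yn-2-yl]oxy}silane, via lithium acetylide 10 (not isolated), via hydroxy tosylate 11 (not isolated)
Conditions: n-BuLi, THF, −78 °C; BF3·OEt2, then 9, −78 °C; H2O; K2CO3, MeOH, rt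
Reagents that add atoms: none
Why: The lithium acetylide with BF3 opens the epoxide at its unsubstituted carbon (the neopentyl tosylate is inert), and base then lets the tertiary alkoxide displace the tosylate (3-exo-tet) to give the transposed epoxide. The C–O bond at the quaternary carbon is never broken, so its configuration is carried over; the former epoxide CH2 becomes C1 and the tosyloxymethyl carbon becomes C9.

Step 7
Reactants: 5 [(4-bromofuran-3-yl)methoxy]tri(propan-2-yl)silane; 12 triethyl{[(2S)-5-[(2S)-2-methyloxiran-2-yl]pent-3-yn-2-yl]oxy}silane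
Product: 14 (2S,6S)-1-[3-bromo-4-({[tri(propan-2-yl)silyl]oxy}methyl)furan-2-yl]-2-methyl-6-[(triethylsilyl)oxy]hept-4-yn-2-ol, via 2-furyllithium 13 (not isolated)
Conditions: LiN(iPr)2 (LDA), THF, −78 °C; 12, BF3·OEt2, −78 °C; H2O
Reagents that add atoms: none
Why: The amide base removes the furan α-proton next to bromine (halogen-directed lithiation, giving C8–Li), and BF3-assisted opening of the 2,2-disubstituted epoxide at its CH2 forms C8–C9. C10 is not the site of attack, so the tertiary alcohol is released with the purchased configuration.

Step 8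
Reactants: 14 (2S,6S)-1-[3-bromo-4-({[tri(propan-2-yl)silyl]oxy}methyl)furan-2-yl]-2-methyl-6-[(triethylsilyl)oxy]hept-4-yn-2-ol
Product: 15 3-bromo-2-{[(2S)-2-methyl-5-{(1S)-1-[(triethylsilyl)oxy]ethyl}-2,3-dihydrofuran-2-yl]methyl}-4-({[tri(propan-2-yl)silyl]oxy}methyl)furan
Conditions: Ph3PAuNTf2 (5 mol %), NaHCO3, 4 Å MS, CH2Cl2, 0 °C to rt
Reagents that add atoms: none
Why: Monovalent gold activates the internal alkyne for anti-addition of the tertiary hydroxyl at C3, the only feasible mode (5-endo-dig; attack at C2 would give an oxetane), and protodeauration gives the 2,3-dihydrofuran, the known cycloisomerisation of homopropargylic alcohols. NaHCO3 keeps the allylic silyloxy enol ether from ionising, and the bromine-bearing, fully flanked furan double bond is a poorer nucleophile toward the gold–alkyne complex than the hydroxyl.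

Step 9
Reactants: 15 3-bromo-2-{[(2S)-2-methyl-5-{(1S)-1-[(triethylsilyl)oxy]ethyl}-2,3-dihydrofuran-2-yl]methyl}-4-({[tri(propan-2-yl)silyl]oxy}methyl)furan
Product: 16 [4-bromo-5-{[(2S)-2-methyl-5-{(1S)-1-[(triethylsilyl)oxy]ethyl}-2,3-dihydrofuran-2-yl]methyl}-3-({[tri(propan-2-yl)silyl]oxy}methyl)furan-2-yl]trimethylsilane
Conditions: LiTMP, Me3SiCl (in situ), THF, −78 °C
Reagents that add atoms: chlorotrimethylsilane, C[Si](C)(C)Cl
Why: The only remaining furan C–H (C12, α to oxygen) is lithiated and silylated in situ, which also suppresses halogen migration. The silyl group will fix the regiochemistry of the furan oxidation in step 18 and has to be installed before any ketone is present.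

Step 10
Reactants: 16 [4-bromo-5-{[(2S)-2-methyl-5-{(1S)-1-[(triethylsilyl)oxy]ethyl}-2,3-dihydrofuran-2-yl]methyl}-3-({[tri(propan-2-yl)silyl]oxy}methyl)furan-2-yl]trimethylsilane
Product: 17 (1S)-1-[(5S)-5-{[3-bromo-5-(trimethylsilyl)-4-({[tri(propan-2-yl)silyl]oxy}methyl)furan-2-yl]methyl}-5-methyl-4,5-dihydrofuran-2-yl]ethan-1-ol
Conditions: Bu4NF, THF, 0 °C
Reagents that add atoms: none
Why: Fluoride cleaves the secondary triethylsilyl ether much faster than the hindered primary triisopropylsilyl ether and leaves the furan C–Si bond intact at 0 °C.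

Step 11
Reactants: 17 (1S)-1-[(5S)-5-{[3-bromo-5-(trimethylsilyl)-4-({[tri(propan-2-yl)silyl]oxy}methyl)furan-2-yl]methyl}-5-methyl-4,5-dihydrofuran-2-yl]ethan-1-ol
Product: 19 2-chloro-1-[2-{[(2S)-5-[(1S)-1-hydroxyethyl]-2-methyl-2,3-dihydrofuran-2-yl]methyl}-5-(trimethylsilyl)-4-({[tri(propan-2-yl)silyl]oxy}methyl)furan-3-yl]ethan-1-one, via dilithio species 18 (not isolated)
Conditions: t-BuLi (3.1 equiv), Et2O, −78 °C; ClCH2C(O)N(OMe)Me, −78 to −30 °C; H2O
Reagents that add atoms: 2-chloro-N-methoxy-N-methylacetamide, CON(C)C(=O)CCl
Why: The first equivalent of t-BuLi forms the C4 lithium alkoxide and the next two effect bromine–lithium exchange at C7 at −78 °C, where neither the enol ether nor the silylfuran is deprotonated. The aryllithium is acylated by the Weinreb amide, whose chelated tetrahedral intermediate survives until the quench and therefore stops at the α-chloro ketone (C6, C5); the alcohol oxidation level at C4 is what makes this organolithium step possible.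

Step 12
Reactants: 19 2-chloro-1-[2-{[(2S)-5-[(1S)-1-hydroxyethyl]-2-methyl-2,3-dihydrofuran-2-yl]methyl}-5-(trimethylsilyl)-4-({[tri(propan-2-yl)silyl]oxy}methyl)furan-3-yl]ethan-1-one
Product: 20 1-[(5S)-5-{[3-(chloroacetyl)-5-(trimethylsilyl)-4-({[tri(propan-2-yl)silyl]oxy}methyl)furan-2-yl]methyl}-5-methyl-4,5-dihydrofuran-2-yl]ethan-1-one
Conditions: MnO2, CH2Cl2, rt
Reagents that add atoms: none
Why: MnO2 oxidises the allylic secondary alcohol (conjugated to the enol ether) under neutral conditions and leaves the α-chloro ketone, silyl groups and enol ether alone. This erases the spectator stereocentre and gives the C4 methyl ketone as an α-alkoxy enone.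

Step 13
Reactants: 20 1-[(5S)-5-{[3-(chloroacetyl)-5-(trimethylsilyl)-4-({[tri(propan-2-yl)silyl]oxy}methyl)furan-2-yl]methyl}-5-methyl-4,5-dihydrofuran-2-yl]ethan-1-one
Product: 21 1-[(5S)-5-{[3-(bromoacetyl)-5-(trimethylsilyl)-4-({[tri(propan-2-yl)silyl]oxy}methyl)furan-2-yl]methyl}-5-methyl-4,5-dihydrofuran-2-yl]ethan-1-one
Conditions: LiBr (excess), acetone, rt
Reagents that add atoms: lithium bromide, [Li+].[Br-]
Why: Finkelstein exchange: the chloride α to the ketone undergoes fast SN2 substitution by bromide, and LiCl, poorly soluble in acetone, precipitates and drives the equilibrium.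

Step 14
Reactants: 21 1-[(5S)-5-{[3-(bromoacetyl)-5-(trimethylsilyl)-4-({[tri(propan-2-yl)silyl]oxy}methyl)furan-2-yl]methyl}-5-methyl-4,5-dihydrofuran-2-yl]ethan-1-one
Product: 23 (4S,10S) ten-membered C6-keto C4-carbinol fused to the silylfuran (C13 as OTIPS), via samarium enolate 22 (not isolated)
Conditions: SmI2 (2.5 equiv), THF, −78 °C, slow addition of 21 (final 0.003 M); H2O quench at −78 °C
Reagents that add atoms: none
Why: Two single-electron transfers from divalent samarium cleave the C5–Br bond (α-halo ketones are reduced far faster than the aryl ketone or the α-alkoxy enone) and give the trivalent samarium enolate 22 of the C6 ketone. Under high dilution and without a proton source the enolate adds through C5 to the C4 methyl ketone in a closed, samarium-bridged transition state; the closest known reaction type is the SmI2-mediated intramolecular Reformatsky (aldol) cyclisation of α-halo carbonyl compounds, an established way to medium and large rings. The one ring closed is the ten-membered carbocycle (nine-membered if counted through the bridging oxygen), formed in a 10-exo-trig mode at the C4 carbonyl with the enolate double bond C5=C6 endocyclic. The new stereocentre C4 is controlled by C10: the tether leaves C10 on the face of the dihydrofuran that carries C9, so C5 can reach the coplanar, conjugated C4 carbonyl only from that face. Which descriptor results then depends on the carbonyl rotamer, and chelation of trivalent samarium between the ring oxygen and the carbonyl oxygen should hold the C=O syn to the ring oxygen; attack on that rotamer from the C9 face gives (4S). The step needs chemoselective reduction of the C–Br bond, ring closure faster than protonation or intermolecular aldol, and no retro-aldol: the first follows from the reduction potentials, the second from slow addition into excess reagent at −78 °C, the third from the stable samarium aldolate chelate and a cold quench.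

Step 15
Reactants: 23 (4S,10S) ten-membered C6-keto C4-carbinol fused to the silylfuran (C13 as OTIPS)
Product: 24 (4S,6S,10S) anti-4,6-diol (C12 SiMe3, C13 OTIPS)
Conditions: Me4NBH(OAc)3, MeCN/AcOH, −30 °C
Reagents that add atoms: none
Why: Evans–Saksena reduction: the C4 hydroxyl exchanges onto boron and delivers hydride to the C6 ketone through a six-membered chair-like transition state, which places the new hydroxyl anti to the C4 oxygen, i.e. (6S). The reagent does not touch the enol ether or the silylfuran, and the low temperature limits exposure to acid.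

Step 16
Reactants: 24 (4S,6S,10S) anti-4,6-diol (C12 SiMe3, C13 OTIPS)
Product: 25 (4S,6S,10S) 4,6,13-triol (C12 SiMe3)
Conditions: Bu4NF, THF, 0 °C to rt
Reagents that add atoms: none
Why: Fluoride removes the primary triisopropylsilyl ether; no stereocentre is involved.

Step 17
Reactants: 25 (4S,6S,10S) 4,6,13-triol (C12 SiMe3)
Product: 26 (4S,6S,10S) C6,C13-diacetate with free C4 hydroxyl (C12 SiMe3)
Conditions: Ac2O, pyridine, DMAP (cat.), CH2Cl2, 0 °C
Reagents that add atoms: acetic anhydride, CC(=O)OC(C)=O
Why: The primary and the secondary hydroxyl are acetylated, while the hindered tertiary C4 hydroxyl is not acylated under these mild conditions.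

Step 18
Reactants: 26 (4S,6S,10S) C6,C13-diacetate with free C4 hydroxyl (C12 SiMe3)
Product: 29 C8-hydroxybutenolide diacetate (C8 epimers), via endoperoxide 27 (not isolated), via silyloxybutenolide 28 (not isolated)
Conditions: O2, hν (visible), tetraphenylporphyrin (cat.), CH2Cl2, −78 °C; then warm to 0 °C, H2O
Reagents that add atoms: dioxygen, O=O
Why: Singlet oxygen adds [4+2] across C8 and C12 of the electron-rich, fully substituted silylfuran, which should react faster than the trisubstituted enol ether at −78 °C. In endoperoxide 27 the silyl group migrates from C12 to the peroxide oxygen with O–O cleavage, so C12 becomes the lactone carbonyl and C8 the silylated lactol 28, which hydrolyses on work-up; C8 forms as epimers that are destroyed in step 19.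

Step 19
Reactants: 29 C8-hydroxybutenolide diacetate (C8 epimers)
Product: 30 target, (4S,6S,10S) with (E)-C8=C9
Conditions: Ac2O, Et3N, DMAP (cat.), CH2Cl2, −20 to 0 °C
Reagents that add atoms: none
Why: Acylation of the lactol hydroxyl (or of its ring-opened keto carboxylate) and loss of acetic acid across C8–C9 is the standard enol-lactonisation route to γ-ylidene butenolides; C9 is the only carbon that can lose a proton. The ten-membered ring allows only the geometry with C7 and C10 cis, which is the (E) isomer of the target.

## Compound list

1 | 3,4-dibromofuran | Brc1cocc1Br | starting material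
2 | 4-bromofuran-3-yllithium | [Li]c1cocc1Br | intermediate
3 | 4-bromofuran-3-carbaldehyde | O=Cc1cocc1Br | intermediate
4 | (4-bromofuran-3-yl)methanol | OCc1cocc1Br | intermediate
5 | [(4-bromofuran-3-yl)methoxy]tri(propan-2-yl)silane | CC(C)[Si](OCc1cocc1Br)(C(C)C)C(C)C | intermediate
6 | (S)-but-3-yn-2-ol | C[C@H](O)C#C | starting material
7 | (S)-(but-3-yn-2-yloxy)triethylsilane | C[C@H](O[Si](CC)(CC)CC)C#C | intermediate
8 | (R)-2-methylglycidol, (2R)-(2-methyloxiran-2-yl)methanol | C[C@@]1(CO)CO1 | starting material
9 | (S)-(2-methyloxiran-2-yl)methyl 4-methylbenzenesulfonate | C[C@@]1(COS(=O)(=O)c2ccc(C)cc2)CO1 | intermediate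
10 | {(3S)-3-[(triethylsilyl)oxy]but-1-yn-1-yl}lithium | [Li]C#C[C@H](C)O[Si](CC)(CC)CC | intermediate
11 | (2S,6S)-2-hydroxy-2-methyl-6-[(triethylsilyl)oxy]hept-4-yn-1-yl 4-methylbenzenesulfonate | C[C@@](O)(COS(=O)(=O)c1ccc(C)cc1)CC#C[C@H](C)O[Si](CC)(CC)CC | intermediate
12 | triethyl{[(2S)-5-[(2S)-2-methyloxiran-2-yl]pent-3-yn-2-yl]oxy}silane | C[C@]1(CC#C[C@H](C)O[Si](CC)(CC)CC)CO1 | intermediate
13 | [3-bromo-4-({[tri(propan-2-yl)silyl]oxy}methyl)furan-2-yl]lithium | [Li]c1occ(CO[Si](C(C)C)(C(C)C)C(C)C)c1Br | intermediate
14 | (2S,6S)-1-[3-bromo-4-({[tri(propan-2-yl)silyl]oxy}methyl)furan-2-yl]-2-methyl-6-[(triethylsilyl)oxy]hept-4-yn-2-ol | C[C@](O)(CC#C[C@H](C)O[Si](CC)(CC)CC)Cc1occ(CO[Si](C(C)C)(C(C)C)C(C)C)c1Br | intermediate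
15 | 3-bromo-2-{[(2S)-2-methyl-5-{(1S)-1-[(triethylsilyl)oxy]ethyl}-2,3-dihydrofuran-2-yl]methyl}-4-({[tri(propan-2-yl)silyl]oxy}methyl)furan | C[C@H](O[Si](CC)(CC)CC)C1=CC[C@@](C)(Cc2occ(CO[Si](C(C)C)(C(C)C)C(C)C)c2Br)O1 | intermediate
16 | [4-bromo-5-{[(2S)-2-methyl-5-{(1S)-1-[(triethylsilyl)oxy]ethyl}-2,3-dihydrofuran-2-yl]methyl}-3-({[tri(propan-2-yl)silyl]oxy}methyl)furan-2-yl]trimethylsilane | C[C@H](O[Si](CC)(CC)CC)C1=CC[C@@](C)(Cc2oc([Si](C)(C)C)c(CO[Si](C(C)C)(C(C)C)C(C)C)c2Br)O1 | intermediate
17 | (1S)-1-[(5S)-5-{[3-bromo-5-(trimethylsilyl)-4-({[tri(propan-2-yl)silyl]oxy}methyl)furan-2-yl]methyl}-5-methyl-4,5-dihydrofuran-2-yl]ethan-1-ol | C[C@H](O)C1=CC[C@@](C)(Cc2oc([Si](C)(C)C)c(CO[Si](C(C)C)(C(C)C)C(C)C)c2Br)O1 | intermediate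
18 | C4 lithium alkoxide, C7 aryllithium derived from 17 | C[C@H](O[Li])C1=CC[C@@](C)(Cc2oc([Si](C)(C)C)c(CO[Si](C(C)C)(C(C)C)C(C)C)c2[Li])O1 | intermediate
19 | 2-chloro-1-[2-{[(2S)-5-[(1S)-1-hydroxyethyl]-2-methyl-2,3-dihydrofuran-2-yl]methyl}-5-(trimethylsilyl)-4-({[tri(propan-2-yl)silyl]oxy}methyl)furan-3-yl]ethan-1-one | C[C@H](O)C1=CC[C@@](C)(Cc2oc([Si](C)(C)C)c(CO[Si](C(C)C)(C(C)C)C(C)C)c2C(=O)CCl)O1 | intermediate
20 | 1-[(5S)-5-{[3-(chloroacetyl)-5-(trimethylsilyl)-4-({[tri(propan-2-yl)silyl]oxy}methyl)furan-2-yl]methyl}-5-methyl-4,5-dihydrofuran-2-yl]ethan-1-one | CC(=O)C1=CC[C@@](C)(Cc2oc([Si](C)(C)C)c(CO[Si](C(C)C)(C(C)C)C(C)C)c2C(=O)CCl)O1 | intermediate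
21 | 1-[(5S)-5-{[3-(bromoacetyl)-5-(trimethylsilyl)-4-({[tri(propan-2-yl)silyl]oxy}methyl)furan-2-yl]methyl}-5-methyl-4,5-dihydrofuran-2-yl]ethan-1-one (C5 bromide, C6 furyl ketone, C4 methyl ketone) | CC(=O)C1=CC[C@@](C)(Cc2oc([Si](C)(C)C)c(CO[Si](C(C)C)(C(C)C)C(C)C)c2C(=O)CBr)O1 | intermediate
22 | trivalent samarium enolate of 21 (C5=C6–O–SmI2) | CC(=O)C1=CC[C@@](C)(Cc2oc([Si](C)(C)C)c(CO[Si](C(C)C)(C(C)C)C(C)C)c2C(=C)O[Sm](I)I)O1 | intermediate
23 | (4S,10S) β-hydroxy ketone: carbocycle C1–C10 with C6 ketone and C4 carbinol (CH3, OH), bridged C3–O–C10 (C2=C3, C10 methyl), fused at C7–C8 to the furan bearing SiMe3 on C12 and CH2OTIPS on C11 | O=C1C[C@](C)(O)C2=CC[C@@](C)(Cc3oc([Si](C)(C)C)c(CO[Si](C(C)C)(C(C)C)C(C)C)c31)O2 | intermediate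
24 | (4S,6S,10S) anti-4,6-diol of 23 | O[C@H]1C[C@](C)(O)C2=CC[C@@](C)(Cc3oc([Si](C)(C)C)c(CO[Si](C(C)C)(C(C)C)C(C)C)c31)O2 | intermediate
25 | (4S,6S,10S) 4,6,13-triol (C12 SiMe3) | O[C@H]1C[C@](C)(O)C2=CC[C@@](C)(Cc3oc([Si](C)(C)C)c(CO)c31)O2 | intermediate
26 | (4S,6S,10S) C6,C13-diacetate with free C4 hydroxyl (C12 SiMe3) | CC(=O)O[C@H]1C[C@](C)(O)C2=CC[C@@](C)(Cc3oc([Si](C)(C)C)c(COC(C)=O)c31)O2 | intermediate
27 | C8,C12-endoperoxide of 26 | CC(=O)O[C@H]1C[C@](C)(O)C2=CC[C@@](C)(CC34OOC(O3)([Si](C)(C)C)C(COC(C)=O)=C41)O2 | intermediate
28 | C8-(trimethylsilyloxy) butenolide diacetate (C8 epimers) | CC(=O)OCC1=C2C(O[Si](C)(C)C)(C[C@]3(C)CC=C(O3)[C@@](C)(O)C[C@@H]2OC(C)=O)OC1=O | intermediate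
29 | C8-hydroxy butenolide diacetate (lactol, C8 epimers) | CC(=O)OCC1=C2C(O)(C[C@]3(C)CC=C(O3)[C@@](C)(O)C[C@@H]2OC(C)=O)OC1=O | intermediate
30 | target CNP0144020.1, (4S,6S,10S), (E)-C8=C9 | CC(=O)OCC1=C2/C(=C\[C@]3(C)CC=C(O3)[C@@](C)(O)C[C@@H]2OC(C)=O)OC1=O | target

## Step count and least certain steps

Total: 19 steps. Longest linear sequence: 16 steps (steps 1–3 and 7–19, from 1 to 30); steps 4–6 build epoxide 12 in parallel.

**Step 14 (key step).** The enolate 22 may be protonated before it reaches C4 (plain loss of bromine), the aldolate may revert on warming, or attack may occur on the carbonyl rotamer that is not chelated and erode the C4 selectivity. All three follow from a strained medium ring having to form from a short-lived enolate. Fallback: separate enolate formation from ring closure. Setting out from 21, zinc dust and Me3SiCl convert the α-bromo ketone regiospecifically into the trimethylsilyl enol ether F1. A Mukaiyama aldol closure promoted by MgBr2·OEt2 (or TiCl4) at high dilution and −78 °C, with the Lewis acid chelated between the dihydrofuran oxygen and the C4 carbonyl oxygen so that the same rotamer is fixed, then gives 23 after aqueous work-up, where the route is rejoined.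

**Step 8.** The neighbouring furan may attack the gold-activated alkyne in competition with the hydroxyl, and the allylic silyloxy enol ether may ionise or hydrate under the Lewis-acidic catalyst as it forms. Fallback: close the dihydrofuran before the furan is present and join the fragments through a C9 aldehyde.
- Setting out from 12, PhCO2Cs/PhCO2H in DMF opens the epoxide at CH2 to the hydroxy benzoate F2.
- The same gold catalyst, now without a competing arene, gives the dihydrofuran benzoate F3.
- K2CO3/MeOH frees the primary alcohol F4, and Dess–Martin periodinane gives the α-quaternary aldehyde F5.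
- Addition of furyllithium 13 gives the carbinol F6 (both C9 epimers).
- F6 is deoxygenated by the Barton–McCombie sequence through the imidazolyl thiocarbonate F7 (thiocarbonyldiimidazole; then Bu3SnH, AIBN) to 15, where the route is rejoined.

**Step 11.** The hindered aryllithium may be protonated by the acidic CH2Cl protons of the amide, or the exchange may be incomplete, so that C7 ends up unsubstituted. Fallback: replace the organolithium acylation by a palladium-catalysed coupling after the C4 ketone is in place. Setting out from 17, MnO2 gives the bromo ketone F8. Stille coupling with tributyl(1-ethoxyethenyl)stannane (Pd2(dba)3, AsPh3, CuI, NMP) gives the 1-ethoxyethenyl furan F9. NBS in aqueous THF then brominates this most electron-rich enol ether and hydrolyses it directly to 21, so that steps 11 to 13 are bypassed.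

**Step 15.** The hindered tertiary C4 hydroxyl may exchange onto boron too slowly, so that hydride arrives without internal delivery and the ring conformation dictates the face, giving the C6 epimer. Acetic acid may also add slowly to the enol ether. Fallback: reduce under chelation control to the syn diol and invert. Setting out from 23, Et2BOMe/NaBH4 (Narasaka–Prasad) gives the (6R) syn diol F10. A Mitsunobu reaction with acetic acid (PPh3, DIAD) inverts C6 and installs the acetate in one operation to give F11. Bu4NF removes the silyl ether to give the primary alcohol F12, and acetylation of that hydroxyl gives 26.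

**Step 19.** The C4 hydroxyl may capture C8 across the ring (transannular ketal formation, already possible at the stage of 29), or the tertiary allylic C4 hydroxyl may be acylated and ionise instead of the lactol. Fallback: mask the C4 hydroxyl over the last two steps. Setting out from 26, N-(trimethylsilyl)imidazole gives the tertiary trimethylsilyl ether F13. Photooxygenation as in step 18 gives the hydroxybutenolide F14, and the Ac2O/Et3N dehydration gives the ylidene butenolide F15. Buffered fluoride (Bu4NF/AcOH, 0 °C) then removes the silyl ether and gives 30.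

## Further compounds

F1 | step 14 | trimethylsilyl enol ether of the C6 ketone (C5=C6–OSiMe3), C4 methyl ketone intact | CC(=O)C1=CC[C@@](C)(Cc2oc([Si](C)(C)C)c(CO[Si](C(C)C)(C(C)C)C(C)C)c2C(=C)O[Si](C)(C)C)O1
F2 | step 8 | (2S,6S)-2-hydroxy-2-methyl-6-[(triethylsilyl)oxy]hept-4-yn-1-yl benzoate | C[C@](O)(CC#C[C@H](C)O[Si](CC)(CC)CC)COC(=O)c1ccccc1
F3 | step 8 | [(2S)-2-methyl-5-{(1S)-1-[(triethylsilyl)oxy]ethyl}-2,3-dihydrofuran-2-yl]methyl benzoate | C[C@H](O[Si](CC)(CC)CC)C1=CC[C@@](C)(COC(=O)c2ccccc2)O1
F4 | step 8 | [(2S)-2-methyl-5-{(1S)-1-[(triethylsilyl)oxy]ethyl}-2,3-dihydrofuran-2-yl]methanol | C[C@H](O[Si](CC)(CC)CC)C1=CC[C@@](C)(CO)O1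
F5 | step 8 | (2S)-2-methyl-5-{(1S)-1-[(triethylsilyl)oxy]ethyl}-2,3-dihydrofuran-2-carbaldehyde | C[C@H](O[Si](CC)(CC)CC)C1=CC[C@@](C)(C=O)O1
F6 | step 8 | [3-bromo-4-({[tri(propan-2-yl)silyl]oxy}methyl)furan-2-yl][(2S)-2-methyl-5-{(1S)-1-[(triethylsilyl)oxy]ethyl}-2,3-dihydrofuran-2-yl]methanol (C9 epimers) | C[C@H](O[Si](CC)(CC)CC)C1=CC[C@@](C)(C(O)c2occ(CO[Si](C(C)C)(C(C)C)C(C)C)c2Br)O1
F7 | step 8 | O-(imidazol-1-ylcarbonothioyl) derivative of F6 (C9 epimers) | C[C@H](O[Si](CC)(CC)CC)C1=CC[C@@](C)(C(OC(=S)n2ccnc2)c2occ(CO[Si](C(C)C)(C(C)C)C(C)C)c2Br)O1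
F8 | step 11 | 1-[(5S)-5-{[3-bromo-5-(trimethylsilyl)-4-({[tri(propan-2-yl)silyl]oxy}methyl)furan-2-yl]methyl}-5-methyl-4,5-dihydrofuran-2-yl]ethan-1-one | CC(=O)C1=CC[C@@](C)(Cc2oc([Si](C)(C)C)c(CO[Si](C(C)C)(C(C)C)C(C)C)c2Br)O1
F9 | step 11 | 1-[(5S)-5-{[3-(1-ethoxyethenyl)-5-(trimethylsilyl)-4-({[tri(propan-2-yl)silyl]oxy}methyl)furan-2-yl]methyl}-5-methyl-4,5-dihydrofuran-2-yl]ethan-1-one | CC(=O)C1=CC[C@@](C)(Cc2oc([Si](C)(C)C)c(CO[Si](C(C)C)(C(C)C)C(C)C)c2C(=C)OCC)O1
F10 | step 15 | (4S,6R,10S) syn-4,6-diol, C6 epimer of 24 | O[C@@H]1C[C@](C)(O)C2=CC[C@@](C)(Cc3oc([Si](C)(C)C)c(CO[Si](C(C)C)(C(C)C)C(C)C)c31)O2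
F11 | step 15 | (4S,6S,10S) C6 acetate with free C4 hydroxyl and C13 OTIPS | CC(=O)O[C@H]1C[C@](C)(O)C2=CC[C@@](C)(Cc3oc([Si](C)(C)C)c(CO[Si](C(C)C)(C(C)C)C(C)C)c31)O2
F12 | step 15 | (4S,6S,10S) C6 acetate with free C4 and C13 hydroxyls | CC(=O)O[C@H]1C[C@](C)(O)C2=CC[C@@](C)(Cc3oc([Si](C)(C)C)c(CO)c31)O2
F13 | step 19 | C4 trimethylsilyl ether of 26 | CC(=O)O[C@H]1C[C@](C)(O[Si](C)(C)C)C2=CC[C@@](C)(Cc3oc([Si](C)(C)C)c(COC(C)=O)c31)O2
F14 | step 19 | C4 trimethylsilyl ether of 29 (C8 epimers) | CC(=O)OCC1=C2C(O)(C[C@]3(C)CC=C(O3)[C@@](C)(O[Si](C)(C)C)C[C@@H]2OC(C)=O)OC1=O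
F15 | step 19 | C4 trimethylsilyl ether of 30 | CC(=O)OCC1=C2/C(=C\[C@]3(C)CC=C(O3)[C@@](C)(O[Si](C)(C)C)C[C@@H]2OC(C)=O)OC1=O
A1 | alternative 1 | ten-membered C10 tertiary allylic alcohol with the ylidene butenolide in place and C3/C4 as acetonide | CC(=O)OCC1=C2/C(=C\[C@@](C)(O)CC[C@@H]3OC(C)(C)O[C@@]3(C)C[C@@H]2OC(C)=O)OC1=O
A2 | alternative 2 | oxygen-bridged bicyclic C8 ketone with exocyclic 2-(trimethylsilyl)ethyl alkylidene ester at C7 | C[Si](C)(C)CCOC(=O)/C(COC(C)=O)=C1\C(=O)C[C@]2(C)CC=C(O2)[C@@](C)(O[Si](CC)(CC)CC)C[C@@H]1OC(C)=O
A3 | alternative 3 | ten-membered C3 ketone with ylidene butenolide and silyl ethers at C4, C6, C10 and C13 | CC(C)(C)[Si](C)(C)OCC1=C2/C(=C\[C@](O[Si](C)(C)C(C)(C)C)(C)CCC(=O)[C@@](C)(O[Si](CC)(CC)CC)C[C@@H]2O[Si](C)(C)C(C)(C)C)OC1=O
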